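**Plan**

- Retrosynthesis: after unmasking the silyl and benzyl ethers, the first skeletal cut removes the aryl bonds C2'–C3' and C5'–C6' of the 4-hydroxy-3,5-dimethoxyphenyl ring. C3'/C4'/C5' with their three oxygens become 1,3-dimethoxyacetone; C2'/C1'/C6' become a 3-(dimethylamino)acrolein carried on oxane C2 (oxane numbered O1, C2 aryl-bearing, C4 OH, C6 2-arylethyl).
- The enabling feature is that this benzene ring is symmetric about C1'–C4', has OMe/OH/OMe on three adjacent carbons and bare CH at C2' and C6'. That is a ketone with two equivalent α-CH2OMe groups plus a 2-substituted malonaldehyde, and the labile p-hydroxybenzylic C2–O1 bond only exists after the last C–C bond is made.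
- Further cuts: the aminomethylene carbon (amide acetal), then C2–C3 and C4–O (Prins closure of the oxane), O1–C2 (oxa-Michael to methyl propiolate) and C5–C6 (allylation of a 3-arylpropanal).
- Forward: aldehyde + allyl gives the homoallylic alcohol, then the β-alkoxyacrylate; the oxane ring closes first (step 5) and the benzene ring last (step 9).
- Stereochemistry: C6 by reagent-controlled Brown allylboration; C2 and C4 all-cis relative to C6 through the chair Prins transition state; the benzannulation creates no stereocentre.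

Key step: step 9

Assumption: enaminal 14 is drawn as its E isomer (formyl anti to NMe2), the usual ground state of such vinylogous formamides; this geometry disappears in the arene.

**Route**

Step 1
Reactants: 1 3-(4-hydroxy-3-methoxyphenyl)propanoic acid
Product: 2 benzyl 3-[4-(benzyloxy)-3-methoxyphenyl]propanoate
Conditions: BnBr (2.3 equiv), K2CO3, DMF, 60 °C
Reagents that add atoms: benzyl bromide, BrCc1ccccc1
Why: Williamson etherification of the phenoxide and SN2 esterification of the carboxylate in one pot mask both acidic groups and leave an ester ready for partial reduction.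

Step 2
Reactants: 2 benzyl 3-[4-(benzyloxy)-3-methoxyphenyl]propanoate
Product: 3 3-[4-(benzyloxy)-3-methoxyphenyl]propanal
Conditions: i-Bu2AlH (1.1 equiv), CH2Cl2, −78 °C; aq KNaC4H4O6
Reagents that add atoms: none
Why: Partial ester reduction with one equivalent of i-Bu2AlH at low temperature should stop at the aldehyde, the aryl benzyl ether being inert to hydride.

Step 3
Reactants: 3 3-[4-(benzyloxy)-3-methoxyphenyl]propanal; 4 allylmagnesium bromide
Product: 6 (3S)-1-[4-(benzyloxy)-3-methoxyphenyl]hex-5-en-3-ol, via diisopinocampheylborinate 5 (not isolated)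
Conditions: (+)-Ipc2BOMe [from (−)-α-pinene], 4, Et2O, 0 °C to rt; add 3 at −78 °C; then NaOH, H2O2
Reagents that add atoms: none
Why: Brown asymmetric allylboration: the B-allyldiisopinocampheylborane formed in the flask transfers allyl through a closed six-membered chair transition state to the Re face of the unbranched aldehyde, so the (−)-α-pinene-derived reagent should set the carbinol centre as S.

Step 4
Reactants: 6 (3S)-1-[4-(benzyloxy)-3-methoxyphenyl]hex-5-en-3-ol; 7 methyl propiolate
Product: 8 methyl (2E)-3-({(3S)-1-[4-(benzyloxy)-3-methoxyphenyl]hex-5-en-3-yl}oxy)prop-2-enoate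
Conditions: N-methylmorpholine, CH2Cl2, rt
Reagents that add atoms: none
Why: Tertiary-amine-catalysed oxa-Michael addition of the secondary alcohol to the propiolate gives the (E)-β-alkoxyacrylate and does not touch the stereocentre.

Step 5
Reactants: 8 methyl (2E)-3-({(3S)-1-[4-(benzyloxy)-3-methoxyphenyl]hex-5-en-3-yl}oxy)prop-2-enoate
Product: 10 methyl 2-[(2S,4R,6S)-6-{2-[4-(benzyloxy)-3-methoxyphenyl]ethyl}-4-hydroxyoxan-2-yl]acetate, via C4 trifluoroacetate 9 (not isolated)
Conditions: CF3CO2H, CH2Cl2, 0 °C to rt; evaporate; K2CO3 (cat.), MeOH, 0 °C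
Reagents that add atoms: trifluoroacetic acid, OC(=O)C(F)(F)F
Why: Prins cyclisation of a vinylogous carbonate: C-protonation of the β-alkoxyacrylate gives an (E)-oxocarbenium ion that the terminal alkene attacks through a chair transition state with both side chains equatorial, the C4 cation is captured equatorially by trifluoroacetate so that C2 and C4 are set all-cis relative to the existing C6 centre (substrate control), and mild methanolysis then frees the C4 alcohol.

Step 6
Reactants: 10 methyl 2-[(2S,4R,6S)-6-{2-[4-(benzyloxy)-3-methoxyphenyl]ethyl}-4-hydroxyoxan-2-yl]acetate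
Product: 11 methyl 2-[(2S,4R,6S)-6-{2-[4-(benzyloxy)-3-methoxyphenyl]ethyl}-4-[(tert-butyldimethylsilyl)oxy]oxan-2-yl]acetate
Conditions: TBSCl, imidazole, DMF, rt
Reagents that add atoms: tert-butyldimethylsilyl chloride, CC(C)(C)[Si](C)(C)Cl
Why: Corey silylation of the equatorial secondary alcohol; the silyl ether tolerates the hydride, amide acetal and alkoxide conditions that follow.

Step 7
Reactants: 11 methyl 2-[(2S,4R,6S)-6-{2-[4-(benzyloxy)-3-methoxyphenyl]ethyl}-4-[(tert-butyldimethylsilyl)oxy]oxan-2-yl]acetate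
Product: 12 2-[(2S,4R,6S)-6-{2-[4-(benzyloxy)-3-methoxyphenyl]ethyl}-4-[(tert-butyldimethylsilyl)oxy]oxan-2-yl]acetaldehyde
Conditions: i-Bu2AlH (1.1 equiv), CH2Cl2, −78 °C; aq KNaC4H4O6
Reagents that add atoms: none
Why: Partial reduction of the methyl ester with i-Bu2AlH at −78 °C should stop at the aldehyde under non-basic conditions that leave the β-alkoxy centre and both ethers untouched.

Step 8
Reactants: 12 2-[(2S,4R,6S)-6-{2-[4-(benzyloxy)-3-methoxyphenyl]ethyl}-4-[(tert-butyldimethylsilyl)oxy]oxan-2-yl]acetaldehyde; 13 N,N-dimethylformamide dimethyl acetal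
Product: 14 (2E)-2-[(2S,4R,6S)-6-{2-[4-(benzyloxy)-3-methoxyphenyl]ethyl}-4-[(tert-butyldimethylsilyl)oxy]oxan-2-yl]-3-(dimethylamino)prop-2-enal
Conditions: 13 (3 equiv), toluene, 90 °C
Reagents that add atoms: none
Why: Aminomethylenation of the α-methylene of an aldehyde by an amide acetal (enaminal condensation) gives the vinylogous formamide, and any retro-oxa-Michael opening of the β-alkoxy aldehyde should reclose to the thermodynamically preferred all-equatorial oxane.

Step 9
Reactants: 14 (2E)-2-[(2S,4R,6S)-6-{2-[4-(benzyloxy)-3-methoxyphenyl]ethyl}-4-[(tert-butyldimethylsilyl)oxy]oxan-2-yl]-3-(dimethylamino)prop-2-enal; 15 1,3-dimethoxyacetone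
Product: 17 4-[(2S,4R,6S)-6-{2-[4-(benzyloxy)-3-methoxyphenyl]ethyl}-4-[(tert-butyldimethylsilyl)oxy]oxan-2-yl]-2,6-dimethoxyphenol, via open-chain dienaminone 16 (not isolated)
Conditions: 15 (2.5 equiv), t-BuOK (3 equiv), THF/t-BuOH 4:1, 0 to 60 °C; then AcOH
Reagents that add atoms: none
Why: Proposed new method: the potassium enolate of 15 should add to the formyl carbon of 14 and lose hydroxide to give the push–pull dienaminone 16; deprotonation at the second methoxymethylene carbon then gives a 1-oxidohexatriene whose carbon terminus bonds to the aminomethine carbon, and loss of dimethylamine with tautomerisation delivers the 2,6-dimethoxyphenoxide, each new aryl C–C bond joining a methoxy-bearing carbon to a ring CH. The closest known reaction types are the base-mediated [3+3] condensation of sodium nitromalonaldehyde or 2-substituted vinamidinium salts with ketones having two enolisable α-positions, which gives para-substituted phenols, and the Jutz-type electrocyclisation of aminotrienes with loss of amine. The benzene ring closes by a thermal disrotatory 6π-electrocyclisation, in Baldwin terms a 6-endo-trig addition of the enolate carbon to the enamine C=C (6-exo-trig if counted on the C=N+ of its iminium resonance form). No stereocentre is created, and the three oxane centres are spectators because oxane C2 sits on a fully substituted alkene carbon with no acidifying carbonyl next to it. The step needs cross-condensation to win over self-aldolisation of 15 and needs no regiocontrol: the self-aldol is reversible under alkoxide whereas aromatisation to the phenoxide is not, and the twofold symmetry of the ketone together with the equivalence of the two electrophilic carbons of 14 in the final ring allows only one arene.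

Step 10
Reactants: 17 4-[(2S,4R,6S)-6-{2-[4-(benzyloxy)-3-methoxyphenyl]ethyl}-4-[(tert-butyldimethylsilyl)oxy]oxan-2-yl]-2,6-dimethoxyphenol
Product: 18 4-[(2S,4R,6S)-6-{2-[4-(benzyloxy)-3-methoxyphenyl]ethyl}-4-hydroxyoxan-2-yl]-2,6-dimethoxyphenol
Conditions: Bu4NF, AcOH, THF, 0 °C to rt
Reagents that add atoms: none
Why: Fluoride-induced desilylation driven by Si–F bond formation, with acetic acid buffering so that the medium does not become basic enough to open the p-hydroxybenzylic ether through a quinone methide.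

Step 11
Reactants: 18 4-[(2S,4R,6S)-6-{2-[4-(benzyloxy)-3-methoxyphenyl]ethyl}-4-hydroxyoxan-2-yl]-2,6-dimethoxyphenol
Product: 19 4-{(2S,4R,6S)-4-hydroxy-6-[2-(4-hydroxy-3-methoxyphenyl)ethyl]oxan-2-yl}-2,6-dimethoxyphenol
Conditions: H2 (1 atm), 10% Pd/C, EtOAc, rt
Reagents that add atoms: none
Why: Heterogeneous catalytic hydrogenolysis should cleave the aryl benzyl ether much faster than the ring benzylic C2–O1 bond, so the reaction is stopped as soon as 18 is consumed.

**Compound list**

1 | 3-(4-hydroxy-3-methoxyphenyl)propanoic acid | COc1cc(CCC(=O)O)ccc1O | starting material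
2 | benzyl 3-[4-(benzyloxy)-3-methoxyphenyl]propanoate | COc1cc(CCC(=O)OCc2ccccc2)ccc1OCc1ccccc1 | intermediate
3 | 3-[4-(benzyloxy)-3-methoxyphenyl]propanal | COc1cc(CCC=O)ccc1OCc1ccccc1 | intermediate
4 | allylmagnesium bromide | C=CC[Mg]Br | starting material
5 | (3S)-1-[4-(benzyloxy)-3-methoxyphenyl]hex-5-en-3-yl diisopinocampheylborinate (isopinocampheyl groups from (−)-α-pinene) | COc1cc(CC[C@H](OB([C@H]2C[C@H]3C[C@@H]([C@@H]2C)C3(C)C)[C@H]2C[C@H]3C[C@@H]([C@@H]2C)C3(C)C)CC=C)ccc1OCc1ccccc1 | intermediate (not isolated)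
6 | (3S)-1-[4-(benzyloxy)-3-methoxyphenyl]hex-5-en-3-ol | COc1cc(CC[C@H](O)CC=C)ccc1OCc1ccccc1 | intermediate
7 | methyl propiolate (methyl prop-2-ynoate) | COC(=O)C#C | starting material
8 | methyl (2E)-3-({(3S)-1-[4-(benzyloxy)-3-methoxyphenyl]hex-5-en-3-yl}oxy)prop-2-enoate | COc1cc(CC[C@H](O/C=C/C(=O)OC)CC=C)ccc1OCc1ccccc1 | intermediate
9 | methyl 2-[(2S,4R,6S)-6-{2-[4-(benzyloxy)-3-methoxyphenyl]ethyl}-4-(trifluoroacetoxy)oxan-2-yl]acetate | COc1cc(CC[C@H]2C[C@@H](OC(=O)C(F)(F)F)C[C@@H](CC(=O)OC)O2)ccc1OCc1ccccc1 | intermediate (not isolated)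
10 | methyl 2-[(2S,4R,6S)-6-{2-[4-(benzyloxy)-3-methoxyphenyl]ethyl}-4-hydroxyoxan-2-yl]acetate | COc1cc(CC[C@H]2C[C@@H](O)C[C@@H](CC(=O)OC)O2)ccc1OCc1ccccc1 | intermediate
11 | methyl 2-[(2S,4R,6S)-6-{2-[4-(benzyloxy)-3-methoxyphenyl]ethyl}-4-[(tert-butyldimethylsilyl)oxy]oxan-2-yl]acetate | COc1cc(CC[C@H]2C[C@@H](O[Si](C)(C)C(C)(C)C)C[C@@H](CC(=O)OC)O2)ccc1OCc1ccccc1 | intermediate
12 | 2-[(2S,4R,6S)-6-{2-[4-(benzyloxy)-3-methoxyphenyl]ethyl}-4-[(tert-butyldimethylsilyl)oxy]oxan-2-yl]acetaldehyde | COc1cc(CC[C@H]2C[C@@H](O[Si](C)(C)C(C)(C)C)C[C@@H](CC=O)O2)ccc1OCc1ccccc1 | intermediate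
13 | N,N-dimethylformamide dimethyl acetal | COC(OC)N(C)C | starting material
14 | (2E)-2-[(2S,4R,6S)-6-{2-[4-(benzyloxy)-3-methoxyphenyl]ethyl}-4-[(tert-butyldimethylsilyl)oxy]oxan-2-yl]-3-(dimethylamino)prop-2-enal | COc1cc(CC[C@H]2C[C@@H](O[Si](C)(C)C(C)(C)C)C[C@@H](/C(C=O)=C\N(C)C)O2)ccc1OCc1ccccc1 | intermediate
15 | 1,3-dimethoxyacetone (1,3-dimethoxypropan-2-one) | COCC(=O)COC | starting material
16 | (3E,5Z)-5-[(2S,4R,6S)-6-{2-[4-(benzyloxy)-3-methoxyphenyl]ethyl}-4-[(tert-butyldimethylsilyl)oxy]oxan-2-yl]-6-(dimethylamino)-1,3-dimethoxyhexa-3,5-dien-2-one (cyclisation-competent geometric isomer drawn) | COc1cc(CC[C@H]2C[C@@H](O[Si](C)(C)C(C)(C)C)C[C@@H](/C(=C\N(C)C)/C=C(OC)\C(=O)COC)O2)ccc1OCc1ccccc1 | intermediate (not isolated)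
17 | 4-[(2S,4R,6S)-6-{2-[4-(benzyloxy)-3-methoxyphenyl]ethyl}-4-[(tert-butyldimethylsilyl)oxy]oxan-2-yl]-2,6-dimethoxyphenol | COc1cc(CC[C@H]2C[C@@H](O[Si](C)(C)C(C)(C)C)C[C@@H](c3cc(OC)c(O)c(OC)c3)O2)ccc1OCc1ccccc1 | intermediate
18 | 4-[(2S,4R,6S)-6-{2-[4-(benzyloxy)-3-methoxyphenyl]ethyl}-4-hydroxyoxan-2-yl]-2,6-dimethoxyphenol | COc1cc(CC[C@H]2C[C@@H](O)C[C@@H](c3cc(OC)c(O)c(OC)c3)O2)ccc1OCc1ccccc1 | intermediate
19 | 4-{(2S,4R,6S)-4-hydroxy-6-[2-(4-hydroxy-3-methoxyphenyl)ethyl]oxan-2-yl}-2,6-dimethoxyphenol | COc1cc(CC[C@H]2C[C@@H](O)C[C@@H](c3cc(OC)c(O)c(OC)c3)O2)ccc1O | target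

**Step count and risks**

Total step count: 11. Longest linear sequence: 11 steps (1 to 19).

Steps most likely to fail:

1. Step 9 (proposed new method). The ketone enolate may be consumed by self-aldolisation faster than it adds to the weakly electrophilic vinylogous formamide. Alternatively, the cyclohexadienolate formed after ring closure may expel the oxane alkoxide instead of dimethylamine, opening the oxane and losing control of C2 on reclosure. The fallback uses known chemistry and sets out from 6. Syringaldehyde is acetylated (Ac2O, pyridine) to 4-formyl-2,6-dimethoxyphenyl acetate F1, whose acetate keeps the aryl group electron-poor enough to suppress 2-oxonia-Cope scrambling and benzylic ionisation. A classical aldehyde Prins cyclisation of 6 with F1 (CF3CO2H, CH2Cl2) should give the all-cis oxane 4-[(2S,4R,6S)-6-{2-[4-(benzyloxy)-3-methoxyphenyl]ethyl}-4-(trifluoroacetoxy)oxan-2-yl]-2,6-dimethoxyphenyl acetate F2. Methanolysis of both esters (K2CO3, MeOH) returns to the route at 18.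

2. Step 8. Self-condensation of the enolisable aldehyde and base-induced retro-oxa-Michael opening of the β-alkoxy aldehyde may compete with aminomethylenation in the hot, methoxide-containing medium. The fallback sets out from 12. Silylation (TMSCl, Et3N, NaI, MeCN) gives the (Z)-trimethylsilyl enol ether of 12 F3 under essentially neutral conditions. Vilsmeier aminomethylenation with (chloromethylene)dimethyliminium chloride (CH2Cl2, 0 °C; aq K2CO3 work-up) then returns to the route at 14.

3. Step 5. C-protonation of the deactivated enol ether may be too slow, so that acid-induced loss or migration of the aryl benzyl group, or 2-oxonia-Cope side-chain exchange, overtakes ring closure. The fallback sets out from 6. An ordinary aldehyde Prins cyclisation with 3-(trimethylsilyl)propynal (CF3CO2H, CH2Cl2, short contact) should give (2S,4R,6S)-2-{2-[4-(benzyloxy)-3-methoxyphenyl]ethyl}-6-[(trimethylsilyl)ethynyl]oxan-4-yl trifluoroacetate F4. K2CO3/MeOH removes the ester and the C-silyl group to give (2S,4R,6S)-2-{2-[4-(benzyloxy)-3-methoxyphenyl]ethyl}-6-ethynyloxan-4-ol F5. Silylation (TBSCl, imidazole) gives tert-butyl{[(2S,4R,6S)-2-{2-[4-(benzyloxy)-3-methoxyphenyl]ethyl}-6-ethynyloxan-4-yl]oxy}dimethylsilane F6. Anti-Markovnikov hydroboration of the terminal alkyne with dicyclohexylborane and oxidation with NaBO3 returns to the route at 12.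

Further compounds
F1 | step 9 | 4-formyl-2,6-dimethoxyphenyl acetate | COc1cc(C=O)cc(OC)c1OC(C)=O
F2 | step 9 | 4-[(2S,4R,6S)-6-{2-[4-(benzyloxy)-3-methoxyphenyl]ethyl}-4-(trifluoroacetoxy)oxan-2-yl]-2,6-dimethoxyphenyl acetate | COc1cc(CC[C@H]2C[C@@H](OC(=O)C(F)(F)F)C[C@@H](c3cc(OC)c(OC(C)=O)c(OC)c3)O2)ccc1OCc1ccccc1
F3 | step 8 | tert-butyl{[(2S,4R,6S)-2-{2-[4-(benzyloxy)-3-methoxyphenyl]ethyl}-6-{(Z)-2-[(trimethylsilyl)oxy]ethenyl}oxan-4-yl]oxy}dimethylsilane (Z isomer drawn, either geometry serves) | COc1cc(CC[C@H]2C[C@@H](O[Si](C)(C)C(C)(C)C)C[C@@H](/C=C\O[Si](C)(C)C)O2)ccc1OCc1ccccc1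
F4 | step 5 | (2S,4R,6S)-2-{2-[4-(benzyloxy)-3-methoxyphenyl]ethyl}-6-[(trimethylsilyl)ethynyl]oxan-4-yl trifluoroacetate | COc1cc(CC[C@H]2C[C@@H](OC(=O)C(F)(F)F)C[C@@H](C#C[Si](C)(C)C)O2)ccc1OCc1ccccc1
F5 | step 5 | (2S,4R,6S)-2-{2-[4-(benzyloxy)-3-methoxyphenyl]ethyl}-6-ethynyloxan-4-ol | COc1cc(CC[C@H]2C[C@@H](O)C[C@@H](C#C)O2)ccc1OCc1ccccc1
F6 | step 5 | tert-butyl{[(2S,4R,6S)-2-{2-[4-(benzyloxy)-3-methoxyphenyl]ethyl}-6-ethynyloxan-4-yl]oxy}dimethylsilane | COc1cc(CC[C@H]2C[C@@H](O[Si](C)(C)C(C)(C)C)C[C@@H](C#C)O2)ccc1OCc1ccccc1
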